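**Strategy.** The oxolane is opened at O1–C2 and the ester is removed, which leaves the chain C5–C4–C3–C(3-arm): four carbons, oxygenated at both ends, whose inner carbons C4 and C3 bear the arylmethyl group and the aryl carbinol carbon C2. That pattern is a butenolide that has taken a nucleophile at its β-carbon and an electrophile at its α-carbon. In one flask a lithiated, silyl-protected vanillin dithiane adds to the (5S)-menthyloxyfuranone and the enolate is benzylated, forming C2–C3 and C4–CH2Ar and both ring stereocentres, trans to one another. The precursor is the crystalline (+)-menthol acetal of 5-hydroxyfuranone; ring bond O1–C2 is closed later under thermodynamic control.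

Key step: step 7

Remark 1 (numbering): target positions are O1, C2 (aryl), C3 (acyloxymethyl arm), C4 (arylmethyl), C5 of the oxolane; butenolide and lactone positions are called "lactone C2" (C=O) to "lactone C5" (acetal).

Remark 2 (configuration): CIP analysis of the target gives (2R,3S,4S), with the C2 aryl trans to the C3 arm and the C3 arm cis to the C4 arylmethyl group. This is the (−)-lariciresinol skeleton and calls for the (5S)-furanone made from (+)-menthol. The anti,anti adduct is (3S,4S,5S) and maps onto C4 (S) and C3 (S) of the target.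

Remark 3: the benzylic carbinol of triol 16 is expected as both epimers (drawn without a descriptor), which does not matter because step 10 passes through a planar benzylic cation.

Step 1
Reactants: 1 furfural
Product: 3 5-hydroxyfuran-2(5H)-one (racemic), via furfural endoperoxide 2 (not isolated)
Conditions: O2, hν (visible), rose bengal (cat.), MeOH, rt
Reagents that add atoms: dioxygen, O=O
Why: Dye-sensitised singlet-oxygen [4+2] cycloaddition to the furan gives endoperoxide 2, which methanol fragments with loss of the formyl carbon as methyl formate to leave the hydroxybutenolide (furfural photo-oxygenation).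

Step 2
Reactants: 3 5-hydroxyfuran-2(5H)-one; 4 (+)-menthol
Product: 6 (5S)-5-[(1S,2R,5S)-menthyloxy]furan-2(5H)-one, via 5R-menthyloxy epimer 5 (not isolated)
Conditions: neat, 100 °C (−H2O); crystallise from petroleum ether, −20 °C; mother liquor re-equilibrated with CSA (cat.) and recrystallised
Reagents that add atoms: none
Why: Thermal acetalisation of the cyclic hemiacetal should give both C5 epimers, and because the acetal centre equilibrates under acid while only the (5S) epimer crystallises, a crystallisation-induced diastereomer transformation should funnel the material into 6.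

Step 3
Reactants: 7 vanillin
Product: 8 3-methoxy-4-(triisopropylsilyloxy)benzaldehyde
Conditions: TIPSCl, imidazole, DMF, rt
Reagents that add atoms: triisopropylsilyl chloride, CC(C)[Si](Cl)(C(C)C)C(C)C
Why: Imidazole-mediated silylation of the phenol; TIPS is chosen because it should withstand n-BuLi, LiAlH4 and mild acid and leave with fluoride at the end without touching the cinnamate.

Step 4
Reactants: 8 3-methoxy-4-(triisopropylsilyloxy)benzaldehyde
Product: 9 2-[3-methoxy-4-(triisopropylsilyloxy)phenyl]-1,3-dithiane
Conditions: propane-1,3-dithiol, BF3·OEt2 (cat.), CH2Cl2, 0 °C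
Reagents that add atoms: propane-1,3-dithiol, SCCCS
Why: Lewis-acid-catalysed dithioacetalisation of an aromatic aldehyde, which gives the Corey–Seebach acyl-anion precursor, with the aryl TIPS ether expected to tolerate catalytic BF3 at 0 °C.

Step 5
Reactants: 8 3-methoxy-4-(triisopropylsilyloxy)benzaldehyde
Product: 10 [3-methoxy-4-(triisopropylsilyloxy)phenyl]methanol
Conditions: NaBH4, MeOH/THF, 0 °C
Reagents that add atoms: none
Why: Borohydride reduction of the aldehyde to the benzylic alcohol, with nothing else in the molecule reducible.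

Step 6
Reactants: 10 [3-methoxy-4-(triisopropylsilyloxy)phenyl]methanol
Product: 11 3-methoxy-4-(triisopropylsilyloxy)benzyl bromide
Conditions: PBr3 (0.4 equiv), Et2O, 0 °C; used crude at once
Reagents that add atoms: phosphorus tribromide, BrP(Br)Br
Why: Bromination of an electron-rich benzylic alcohol with PBr3 (bromide displacement on the phosphite ester), the labile bromide being carried forward without chromatography.

Step 7
Reactants: 9 2-[3-methoxy-4-(triisopropylsilyloxy)phenyl]-1,3-dithiane; 6 (5S)-5-[(1S,2R,5S)-menthyloxy]furan-2(5H)-one; 11 3-methoxy-4-(triisopropylsilyloxy)benzyl bromide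
Product: 14 (3S,4S,5S)-5-[(1S,2R,5S)-menthyloxy]-3-[3-methoxy-4-(triisopropylsilyloxy)benzyl]-4-{2-[3-methoxy-4-(triisopropylsilyloxy)phenyl]-1,3-dithian-2-yl}oxolan-2-one, via lithiated dithiane 12 (not isolated), via lithium enolate 13 (not isolated)
Conditions: n-BuLi, THF, −78 to −20 °C; then 6, −78 °C; then 11, DMPU, −78 to −20 °C; aq. NH4Cl
Reagents that add atoms: none
Why: n-BuLi removes the C2–H of dithiane 9 to give the sulfur-stabilised benzylic anion 12, which adds in Michael fashion to the β-carbon (lactone C4) of butenolide 6, and the lithium enolate 13 so formed is C-benzylated at lactone C3 by bromide 11 in an SN2 step once DMPU is added. The closest known reaction type is the one-flask conjugate addition–enolate alkylation of 5-alkoxyfuran-2(5H)-ones with lithiated dithioacetals and benzylic halides. No ring is closed, so no closure mode applies. The new stereocentre at lactone C4 (target C3) is controlled by the C5 menthyloxy acetal, which blocks one face of the flat butenolide so that 12 enters anti to it; the new stereocentre at lactone C3 (target C4) is controlled by the newly installed dithianyl group, the enolate being alkylated on the face away from it, which should give the 3,4-trans-4,5-trans lactone. The step needs 1,4- over 1,2-addition, secured by the soft delocalised anion at −78 °C, and C-alkylation faster than proton exchange or addition to a second butenolide, secured by the reactive benzylic bromide and the polar cosolvent.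

Step 8
Reactants: 14 the trans,trans dithianyl lactone
Product: 15 (3S,4S,5S)-5-[(1S,2R,5S)-menthyloxy]-3-[3-methoxy-4-(triisopropylsilyloxy)benzyl]-4-[3-methoxy-4-(triisopropylsilyloxy)benzoyl]oxolan-2-one
Conditions: Hg(ClO4)2·3H2O, CaCO3, THF/H2O (5:1), 0 °C
Reagents that add atoms: water, O
Why: Thiophilic Hg(II)-assisted hydrolysis of the dithioacetal (Corey–Seebach unmasking) under carbonate buffering, which should spare the lactone acetal and the aryl silyl ethers, while the ring stereocentres already sit in the thermodynamically preferred trans arrangement.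

Step 9
Reactants: 15 the keto lactone
Product: 16 (2S,3S)-2-{hydroxy[3-methoxy-4-(triisopropylsilyloxy)phenyl]methyl}-3-[3-methoxy-4-(triisopropylsilyloxy)benzyl]butane-1,4-diol (both carbinol epimers)
Conditions: LiAlH4, THF, 0 °C to rt; aq. NaOH work-up
Reagents that add atoms: none
Why: Exhaustive LiAlH4 reduction, in which the ketone gives the benzylic carbinol and the acylal-type lactone is reduced at both carbons to the 1,4-diol with release of menthol, the transient aldehydes being reduced faster than they can enolise so that both carbon stereocentres are retained.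

Step 10
Reactants: 16 the triol
Product: 17 [(2R,3S,4S)-2-[3-methoxy-4-(triisopropylsilyloxy)phenyl]-4-[3-methoxy-4-(triisopropylsilyloxy)benzyl]oxolan-3-yl]methanol
Conditions: CSA (10 mol%), CH2Cl2, 0 °C to rt; quench with Et3N
Reagents that add atoms: none
Why: Acid-catalysed SN1 cycloetherification, in which the electron-rich benzylic carbinol ionises, the C5 hydroxyl captures the cation in a 5-exo closure (the C3-arm hydroxyl could only form an oxetane), and reversible ionisation of the benzylic ether should place the C2 aryl trans to the C3 hydroxymethyl group, so that C2 (R) is set by the C3 stereocentre under thermodynamic control.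

Step 11
Reactants: 18 p-coumaric acid
Product: 20 (E)-3-[4-(tert-butyldimethylsilyloxy)phenyl]prop-2-enoic acid, via bis-silyl coumarate 19 (not isolated)
Conditions: TBSCl (2.2 equiv), imidazole, DMF, rt; then AcOH/THF/H2O, rt
Reagents that add atoms: tert-butyldimethylsilyl chloride, CC(C)(C)[Si](C)(C)Cl
Why: Silylation of both acidic OH groups followed by selective hydrolysis of the much more labile silyl ester in aqueous acetic acid, which leaves the aryl silyl ether in place (standard protection of a hydroxycinnamic acid).

Step 12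
Reactants: 17 the bis-TIPS oxolane alcohol; 20 (E)-3-[4-(tert-butyldimethylsilyloxy)phenyl]prop-2-enoic acid
Product: 21 [(2R,3S,4S)-2-[3-methoxy-4-(triisopropylsilyloxy)phenyl]-4-[3-methoxy-4-(triisopropylsilyloxy)benzyl]oxolan-3-yl]methyl (E)-3-[4-(tert-butyldimethylsilyloxy)phenyl]prop-2-enoate
Conditions: DCC, DMAP (cat.), CH2Cl2, 0 °C to rt
Reagents that add atoms: none
Why: Steglich esterification of the only free hydroxyl of 17, under neutral conditions that should keep the E-alkene and all silyl ethers intact.

Step 13
Reactants: 21 the tris-silyl ester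
Product: 22 lariciresinol p-coumarate, [(2R,3S,4S)-2-(4-hydroxy-3-methoxyphenyl)-4-(4-hydroxy-3-methoxybenzyl)oxolan-3-yl]methyl (E)-3-(4-hydroxyphenyl)prop-2-enoate
Conditions: TBAF (3.3 equiv), AcOH (3.3 equiv), THF, 0 °C
Reagents that add atoms: none
Why: Fluoride-induced cleavage of the three aryl silyl ethers, buffered with acetic acid so that the liberated phenoxides are protonated at once and the cinnamate ester is neither cleaved nor transesterified.

**Compound list**

1 | furfural | O=Cc1ccco1 | starting material
2 | furfural 2,5-endoperoxide (2,3,7-trioxabicyclo[2.2.1]hept-5-ene-1-carbaldehyde, racemic) | O=CC12C=CC(OO1)O2 | intermediate (not isolated)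
3 | 5-hydroxyfuran-2(5H)-one (racemic) | OC1OC(=O)C=C1 | intermediate
4 | (+)-menthol, (1S,2R,5S)-2-isopropyl-5-methylcyclohexanol | CC(C)[C@H]1CC[C@H](C)C[C@@H]1O | starting material
5 | (5R)-5-[(1S,2R,5S)-menthyloxy]furan-2(5H)-one | CC(C)[C@H]1CC[C@H](C)C[C@@H]1O[C@@H]1OC(=O)C=C1 | intermediate (not isolated)
6 | (5S)-5-[(1S,2R,5S)-menthyloxy]furan-2(5H)-one | CC(C)[C@H]1CC[C@H](C)C[C@@H]1O[C@H]1OC(=O)C=C1 | intermediate
7 | vanillin | COc1cc(C=O)ccc1O | starting material
8 | 3-methoxy-4-(triisopropylsilyloxy)benzaldehyde | COc1cc(C=O)ccc1O[Si](C(C)C)(C(C)C)C(C)C | intermediate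
9 | 2-[3-methoxy-4-(triisopropylsilyloxy)phenyl]-1,3-dithiane | COc1cc(C2SCCCS2)ccc1O[Si](C(C)C)(C(C)C)C(C)C | intermediate
10 | [3-methoxy-4-(triisopropylsilyloxy)phenyl]methanol | COc1cc(CO)ccc1O[Si](C(C)C)(C(C)C)C(C)C | intermediate
11 | 3-methoxy-4-(triisopropylsilyloxy)benzyl bromide | COc1cc(CBr)ccc1O[Si](C(C)C)(C(C)C)C(C)C | intermediate
12 | 2-lithio-2-[3-methoxy-4-(triisopropylsilyloxy)phenyl]-1,3-dithiane | [Li]C1(c2ccc(O[Si](C(C)C)(C(C)C)C(C)C)c(OC)c2)SCCCS1 | intermediate (not isolated)
13 | lithium enolate of the (4S,5S) conjugate adduct | CC(C)[C@H]1CC[C@H](C)C[C@@H]1O[C@H]1OC(O[Li])=C[C@@H]1C1(c2ccc(O[Si](C(C)C)(C(C)C)C(C)C)c(OC)c2)SCCCS1 | intermediate (not isolated)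
14 | (3S,4S,5S)-5-[(1S,2R,5S)-menthyloxy]-3-[3-methoxy-4-(triisopropylsilyloxy)benzyl]-4-{2-[3-methoxy-4-(triisopropylsilyloxy)phenyl]-1,3-dithian-2-yl}oxolan-2-one | CC(C)[C@H]1CC[C@H](C)C[C@@H]1O[C@H]1OC(=O)[C@@H](Cc2ccc(O[Si](C(C)C)(C(C)C)C(C)C)c(OC)c2)[C@@H]1C1(c2ccc(O[Si](C(C)C)(C(C)C)C(C)C)c(OC)c2)SCCCS1 | intermediate
15 | (3S,4S,5S)-5-[(1S,2R,5S)-menthyloxy]-3-[3-methoxy-4-(triisopropylsilyloxy)benzyl]-4-[3-methoxy-4-(triisopropylsilyloxy)benzoyl]oxolan-2-one | CC(C)[C@H]1CC[C@H](C)C[C@@H]1O[C@H]1OC(=O)[C@@H](Cc2ccc(O[Si](C(C)C)(C(C)C)C(C)C)c(OC)c2)[C@@H]1C(=O)c1ccc(O[Si](C(C)C)(C(C)C)C(C)C)c(OC)c1 | intermediate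
16 | (2S,3S)-2-{hydroxy[3-methoxy-4-(triisopropylsilyloxy)phenyl]methyl}-3-[3-methoxy-4-(triisopropylsilyloxy)benzyl]butane-1,4-diol (carbinol epimers) | OC(c1ccc(O[Si](C(C)C)(C(C)C)C(C)C)c(OC)c1)[C@H](CO)[C@@H](CO)Cc1ccc(O[Si](C(C)C)(C(C)C)C(C)C)c(OC)c1 | intermediate
17 | [(2R,3S,4S)-2-[3-methoxy-4-(triisopropylsilyloxy)phenyl]-4-[3-methoxy-4-(triisopropylsilyloxy)benzyl]oxolan-3-yl]methanol | COc1cc(C[C@@H]2CO[C@@H](c3ccc(O[Si](C(C)C)(C(C)C)C(C)C)c(OC)c3)[C@@H]2CO)ccc1O[Si](C(C)C)(C(C)C)C(C)C | intermediate
18 | p-coumaric acid | O=C(O)/C=C/c1ccc(O)cc1 | starting material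
19 | tert-butyldimethylsilyl (E)-3-[4-(tert-butyldimethylsilyloxy)phenyl]prop-2-enoate | CC(C)(C)[Si](C)(C)OC(=O)/C=C/c1ccc(O[Si](C)(C)C(C)(C)C)cc1 | intermediate (not isolated)
20 | (E)-3-[4-(tert-butyldimethylsilyloxy)phenyl]prop-2-enoic acid | O=C(O)/C=C/c1ccc(O[Si](C)(C)C(C)(C)C)cc1 | intermediate
21 | [(2R,3S,4S)-2-[3-methoxy-4-(triisopropylsilyloxy)phenyl]-4-[3-methoxy-4-(triisopropylsilyloxy)benzyl]oxolan-3-yl]methyl (E)-3-[4-(tert-butyldimethylsilyloxy)phenyl]prop-2-enoate | COc1cc(C[C@@H]2CO[C@@H](c3ccc(O[Si](C(C)C)(C(C)C)C(C)C)c(OC)c3)[C@@H]2COC(=O)/C=C/c2ccc(O[Si](C)(C)C(C)(C)C)cc2)ccc1O[Si](C(C)C)(C(C)C)C(C)C | intermediate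
22 | lariciresinol p-coumarate, (2R,3S,4S) | COc1cc(C[C@@H]2CO[C@@H](c3ccc(O)c(OC)c3)[C@@H]2COC(=O)/C=C/c2ccc(O)cc2)ccc1O | target

**Step count.** 13 steps in total. The longest linear sequence is 9 steps, from vanillin 7 through steps 3, 5, 6, 7, 8, 9, 10, 12 and 13.

**Steps most likely to fail**

Step 7. The enolate 13 may be protonated, or may add to a second molecule of 6, before it is benzylated; the alkylation may also stall next to the quaternary dithiane carbon. The fallback separates the two bond formations. It sets out from 9 and 6: the conjugate addition alone is quenched with aqueous NH4Cl, which should give the trans 4-dithianyl-5-menthyloxy lactone F1. F1 is then deprotonated with LDA in THF/DMPU at −78 °C and alkylated with bromide 11 on the face away from the dithianyl group. This comes back to the route at 14.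

Step 10. Ionisation of the benzylic carbinol may be followed by Friedel–Crafts attack of the arylmethyl ring on the cation (aryltetralin formation), by incomplete equilibration at C2, or by loss of silyl groups. The fallback moves the closure to the free phenols and makes the ester without protecting groups. It sets out from 16: TBAF/AcOH should remove both TIPS groups to give the free phenolic triol F2. Its p-hydroxybenzylic alcohol should close through the p-quinone methide under much weaker acid (PPTS, cat.) to (−)-lariciresinol F3. F3 is then esterified at its only aliphatic hydroxyl with unprotected p-coumaric acid 18 under Mitsunobu conditions (PPh3, DIAD, THF), in which only the carboxylic acid is acidic enough to act as pronucleophile and phenols are not activated. This comes back to the route at 22 and bypasses steps 11 to 13.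

Step 8. The unmasking may be slow at the hindered dithioacetal, or may be accompanied by cleavage of the menthyl acetal or the silyl ethers by the Lewis-acidic mercury salt. The fallback reverses the order of reduction and unmasking. It sets out from 14: LiAlH4 in THF should first give the dithiane diol F4 with release of menthol, so that no acetal remains. Alkylative unmasking with MeI and CaCO3 in aqueous MeCN (no heavy metal, no acid) should then give the keto diol F5, which is reduced at once with NaBH4 in MeOH. This comes back to the route at 16.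

**Further compounds**

F1 | step 7 | (4S,5S)-5-[(1S,2R,5S)-menthyloxy]-4-{2-[3-methoxy-4-(triisopropylsilyloxy)phenyl]-1,3-dithian-2-yl}oxolan-2-one | CC(C)[C@H]1CC[C@H](C)C[C@@H]1O[C@H]1OC(=O)C[C@@H]1C1(c2ccc(O[Si](C(C)C)(C(C)C)C(C)C)c(OC)c2)SCCCS1
F2 | step 10 | (2S,3S)-2-[hydroxy(4-hydroxy-3-methoxyphenyl)methyl]-3-(4-hydroxy-3-methoxybenzyl)butane-1,4-diol (carbinol epimers) | OC(c1ccc(O)c(OC)c1)[C@H](CO)[C@@H](CO)Cc1ccc(O)c(OC)c1
F3 | step 10 | (−)-lariciresinol, (2R,3S,4S) | COc1cc(C[C@@H]2CO[C@@H](c3ccc(O)c(OC)c3)[C@@H]2CO)ccc1O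
F4 | step 8 | (2S,3S)-2-{2-[3-methoxy-4-(triisopropylsilyloxy)phenyl]-1,3-dithian-2-yl}-3-[3-methoxy-4-(triisopropylsilyloxy)benzyl]butane-1,4-diol | COc1cc(C2(SCCCS2)[C@H](CO)[C@@H](CO)Cc2ccc(O[Si](C(C)C)(C(C)C)C(C)C)c(OC)c2)ccc1O[Si](C(C)C)(C(C)C)C(C)C
F5 | step 8 | (2S,3S)-4-hydroxy-2-(hydroxymethyl)-1-[3-methoxy-4-(triisopropylsilyloxy)phenyl]-3-[3-methoxy-4-(triisopropylsilyloxy)benzyl]butan-1-one | O=C(c1ccc(O[Si](C(C)C)(C(C)C)C(C)C)c(OC)c1)[C@H](CO)[C@@H](CO)Cc1ccc(O[Si](C(C)C)(C(C)C)C(C)C)c(OC)c1
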